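**Plan**

Numbering follows the 2H-cyclohepta[b]furan-2-one core of the target (O1, C2, C3, C3a, C4–C8, C8a): C5 carries OH, C6 CH3, C7 OH and the butenoyl group, C8 the ester.
Retrosynthesis: the C8 ester oxygen and the C5 hydroxyl lie on the same face and are 1,4-related across the seven-membered ring, so both are traced back to one ether oxygen bridging C5 and C8. Then the ester, C7–C(acyl) and the lactone bonds O1–C2 and C3–C3a (with the exocyclic CH2) are cut, and last the ring bonds C8–C8a and C4–C5.
Forward: a (4+3) cycloaddition joins 3-methylfuran (C5, C6 with its methyl, C7, C8 and the bridge oxygen) to an alkoxy-siloxyallyl cation (C8a–C3a–C4, with C3a the carbonyl carbon between the oxygenated C8a and the CH2 C4). This closes the seven-membered ring as an 8-oxabicyclo[3.2.1]octenone; the butenolide ring is then annulated on the C3a ketone and C8a oxygen, and the oxygen bridge is opened last.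
Stereochemistry: one bought stereocenter, (S)-1-phenylethanol, fixes C8a, C8 and C5 in the cycloaddition. C3a (hydride), C6 (hydroboration) and C7 (acyl anion addition) are relayed by the exo face of the oxabicycle. C5 is inverted twice (iodide in, oxygen back), and the ester stereocenter is bought as (2S)-2-methylbutanoyl chloride.
Key step: step 3

Assumption: (S)-1-phenylethanol is taken to lead to the required (1R,2S,5R) adduct; if the sense is opposite, (R)-1-phenylethanol is used with no other change.

**Route**

Step 1
Reactants: 1 1,1-dimethoxypropan-2-one; 2 (S)-1-phenylethanol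
Product: 3 1-methoxy-1-[(1S)-1-phenylethoxy]propan-2-one (both epimers at the acetal carbon)
Conditions: 1 (3 equiv), TsOH·H2O (cat.), cyclohexane, 80 °C, MeOH distilled off
Reagents that add atoms: none
Why: Acid-catalysed transacetalisation, in which excess 1 and removal of methanol drive exchange of one methoxy group for the chiral alkoxy group, and the new acetal carbon need not be controlled because it becomes planar in step 3.

Step 2
Reactants: 3 1-methoxy-1-[(1S)-1-phenylethoxy]propan-2-one
Product: 4 triethyl({3-methoxy-3-[(1S)-1-phenylethoxy]prop-1-en-2-yl}oxy)silane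
Conditions: LiN(i-Pr)2, THF, −78 °C; Et3SiCl, −78 to 0 °C
Reagents that add atoms: chlorotriethylsilane CC[Si](Cl)(CC)CC
Why: Silyl enol ether formation, in which the lithium amide removes a proton from the unhindered methyl group and the enolate is trapped on oxygen, giving the 2-siloxyallyl acetal that serves as the oxyallyl cation precursor.

Step 3
Reactants: 4 triethyl({3-methoxy-3-[(1S)-1-phenylethoxy]prop-1-en-2-yl}oxy)silane; 5 3-methylfuran
Product: 7 (1R,2S,5R)-6-methyl-2-[(1S)-1-phenylethoxy]-8-oxabicyclo[3.2.1]oct-6-en-3-one, via alkoxy-siloxyallyl cation 6 (not isolated)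
Conditions: 5 (5 equiv), Me3SiOTf (10 mol %), CH2Cl2, −95 °C
Reagents that add atoms: none
Why: Me3SiOTf removes the methoxy group of the mixed acetal to give the W-shaped 1-alkoxy-2-siloxyallyl cation 6, which adds across the two α-carbons of 3-methylfuran, after which loss of the silyl group frees the ketone and regenerates a silyl triflate. The closest known reaction type is the Lewis-acid-induced (4+3) cycloaddition of acetal-derived 1-alkoxy-2-siloxyallyl cations, chiral 1-phenylethoxy ones included, with furan. Two rings arise from the same two bonds, the cycloheptenone (three cation carbons plus four furan carbons) and the oxygen-bridged tetrahydropyranone: the CH2 terminus (future C4) leads and bonds to furan C2 (future C5), and the ring is closed by the lagging bond between the alkoxy-bearing carbon (future C8a) and furan C5 (future C8), a concerted but asynchronous closure that at the stepwise limit is attack of an enol silane carbon on the furan oxocarbenium carbon (seven-membered ring, enol-endo and exo-trig). C5 and C8 come out cis because the furan oxygen bridges them (suprafacial addition), C8a comes out with its alkoxy group equatorial and trans to the bridge because the alkoxy group is Z in the cation and the transition state is compact, and the absolute sense comes from the (S)-1-phenylethyl group, whose phenyl ring covers one face of the planar cation. The step needs regioselectivity (methyl on the alkene carbon next to the CH2-derived bridgehead), secured by the higher nucleophilicity of the furan carbon next to the methyl group toward the leading CH2 terminus and by the bulky alkoxy terminus preferring the unhindered furan carbon, and it needs facial selectivity, secured by the auxiliary at −95 °C.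

Step 4
Reactants: 7 (1R,2S,5R)-6-methyl-2-[(1S)-1-phenylethoxy]-8-oxabicyclo[3.2.1]oct-6-en-3-one
Product: 8 (1R,2S,5R)-2-hydroxy-6-methyl-8-oxabicyclo[3.2.1]oct-6-en-3-one
Conditions: BCl3, CH2Cl2, −78 °C; then H2O
Reagents that add atoms: none
Why: Lewis-acid cleavage of a secondary benzylic ether, in which BCl3 chelates the ketone and the neighbouring ether oxygen and the 1-phenylethyl group leaves as a stabilised benzylic cation while the dialkyl bridge ether and the alkene stay intact at −78 °C, so no stereocenter is touched.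

Step 5
Reactants: 8 (1R,2S,5R)-2-hydroxy-6-methyl-8-oxabicyclo[3.2.1]oct-6-en-3-one
Product: 10 (5R,8R,8aR)-6-methyl-4,5,8,8a-tetrahydro-2H-5,8-epoxycyclohepta[b]furan-2-one, via phosphorane ester 9 (not isolated)
Conditions: Ph3P=C=C=O (Bestmann ylide), toluene, 90 °C
Reagents that add atoms: (triphenylphosphoranylidene)ketene O=C=C=P(c1ccccc1)(c1ccccc1)c1ccccc1
Why: Bestmann butenolide synthesis, in which the hydroxyl adds to the ketene ylide to give the acyl-stabilised phosphorane ester 9 and this closes the five-membered ring by intramolecular Wittig olefination of the adjacent ketone, leaving the C8a–O bond and its configuration untouched.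

Step 6
Reactants: 10 (5R,8R,8aR)-6-methyl-4,5,8,8a-tetrahydro-2H-5,8-epoxycyclohepta[b]furan-2-one
Product: 12 (3aS,5R,8R,8aR)-3-[(dimethylamino)methyl]-6-methyl-3,3a,4,5,8,8a-hexahydro-2H-5,8-epoxycyclohepta[b]furan-2-one (C3 epimers), via lithium enolate 11 (not isolated)
Conditions: Li[HB(s-Bu)3], THF, −78 °C; then [CH2=NMe2]I, −78 to 0 °C
Reagents that add atoms: N,N-dimethylmethylideneammonium iodide (Eschenmoser's salt) C=[N+](C)C.[I-]
Why: Conjugate hydride reduction of the butenolide followed by Mannich trapping of the lactone enolate, in which hydride reaches C3a from the open face on the side of the oxygen bridge (the other face is blocked by the C6=C7 bridge) so that the lactone becomes cis-fused with H3a cis to H8a, while the C3 configuration is irrelevant because C3 becomes sp2 in step 12.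

Step 7
Reactants: 12 (3aS,5R,8R,8aR)-3-[(dimethylamino)methyl]-6-methyl-3,3a,4,5,8,8a-hexahydro-2H-5,8-epoxycyclohepta[b]furan-2-one
Product: 14 (3aS,5R,6R,7R,8R,8aR)-3-[(dimethylamino)methyl]-7-hydroxy-6-methyloctahydro-2H-5,8-epoxycyclohepta[b]furan-2-one, via B-alkyl-9-BBN adduct 13 (not isolated)
Conditions: 9-BBN dimer, THF, 60 °C; then NaBO3·4H2O, THF–H2O, rt
Reagents that add atoms: sodium perborate [Na+].[Na+].O[B-]1(O)OO[B-](O)(O)OO1
Why: Hydroboration–oxidation, in which the borane adds to the strained trisubstituted alkene from the exo face (syn to the oxygen bridge) with boron on the less substituted C7, so that hydrogen enters C6 on the bridge side and the methyl group ends endo, and the oxidation keeps the C7 configuration while lactone and amine are inert to 9-BBN.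

Step 8
Reactants: 14 (3aS,5R,6R,7R,8R,8aR)-3-[(dimethylamino)methyl]-7-hydroxy-6-methyloctahydro-2H-5,8-epoxycyclohepta[b]furan-2-one
Product: 15 (3aS,5R,6S,8S,8aR)-3-[(dimethylamino)methyl]-6-methylhexahydro-2H-5,8-epoxycyclohepta[b]furan-2,7(3H)-dione
Conditions: Dess–Martin periodinane, NaHCO3, CH2Cl2, 0 °C to rt
Reagents that add atoms: none
Why: Dess–Martin oxidation of the secondary alcohol to the ketone under buffered, non-basic conditions that should not epimerise the neighbouring C6 center or open the bridge by β-elimination.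

Step 9
Reactants: 16 but-2-yn-1-ol
Product: 17 1-methoxybut-2-yne
Conditions: NaH, THF, 0 °C; MeI, 0 °C to rt
Reagents that add atoms: iodomethane CI
Why: Williamson ether synthesis, the sodium alkoxide of the propargylic alcohol being methylated by iodomethane.

Step 10
Reactants: 17 1-methoxybut-2-yne
Product: 18 1-methoxybuta-1,2-diene (racemic allene)
Conditions: KOt-Bu (cat.), 70 °C, product distilled out
Reagents that add atoms: none
Why: Base-catalysed propargyl-to-allenyl isomerisation of a propargylic ether, the standard access to 1-alkoxyallenes, with the allene removed by distillation before it isomerises further.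

Step 11
Reactants: 15 (3aS,5R,6S,8S,8aR)-3-[(dimethylamino)methyl]-6-methylhexahydro-2H-5,8-epoxycyclohepta[b]furan-2,7(3H)-dione; 18 1-methoxybuta-1,2-diene
Product: 21 (3aS,5R,6S,7S,8S,8aR)-7-[(2E)-but-2-enoyl]-3-[(dimethylamino)methyl]-7-hydroxy-6-methyloctahydro-2H-5,8-epoxycyclohepta[b]furan-2-one, via lithiated methoxyallene 19 (not isolated), via lithium alkoxide 20 (not isolated)
Conditions: 18, n-BuLi, THF, −78 °C; 15, −78 °C; then 1 M aq. HCl, THF, 0 °C; NaHCO3 work-up
Reagents that add atoms: water O
Why: Addition of a lithiated alkoxyallene (an acyl anion equivalent) to a ketone and acid hydrolysis of the allenyl enol ether, in which the organolithium attacks C7 from the exo face syn to the oxygen bridge so that the new C–C bond is cis to the bridge and the hydroxyl is endo, and protonation at the central allene carbon, hydrolysis and equilibration give the (E)-but-2-enoyl group.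

Step 12
Reactants: 21 (3aS,5R,6S,7S,8S,8aR)-7-[(2E)-but-2-enoyl]-3-[(dimethylamino)methyl]-7-hydroxy-6-methyloctahydro-2H-5,8-epoxycyclohepta[b]furan-2-one
Product: 23 (3aS,5R,6S,7S,8S,8aR)-7-[(2E)-but-2-enoyl]-7-hydroxy-6-methyl-3-methylideneoctahydro-2H-5,8-epoxycyclohepta[b]furan-2-one, via trimethylammonium iodide 22 (not isolated)
Conditions: MeI, THF, rt; then aq. NaHCO3, EtOAc, rt
Reagents that add atoms: none
Why: Quaternisation of the Mannich base and E1cB (Hofmann-type) elimination of trimethylamine unmask the α-methylene lactone, the dimethylamino group being the only site nucleophilic toward iodomethane.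

Step 13
Reactants: 23 (3aS,5R,6S,7S,8S,8aR)-7-[(2E)-but-2-enoyl]-7-hydroxy-6-methyl-3-methylideneoctahydro-2H-5,8-epoxycyclohepta[b]furan-2-one; 24 (2S)-2-methylbutanoyl chloride
Product: 26 (3aS,5S,6R,7S,8S,8aR)-7-[(2E)-but-2-enoyl]-7-hydroxy-5-iodo-6-methyl-3-methylidene-2-oxooctahydro-2H-cyclohepta[b]furan-8-yl (2S)-2-methylbutanoate, via acyl iodide 25 (not isolated)
Conditions: 24, NaI, MeCN, 0 °C; then 23, 0 °C to rt, dark
Reagents that add atoms: sodium iodide [Na+].[I-]
Why: Acylative cleavage of a cyclic ether by an acyl iodide made from the acyl chloride and NaI, in which the bridge oxygen is acylated and iodide opens the oxonium ion by SN2 attack at C5, the bridgehead not flanked by the quaternary C7 or the oxygenated C8a, so that the ester stays on C8 with retention and C5 takes iodine with inversion.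

Step 14
Reactants: 26 (3aS,5S,6R,7S,8S,8aR)-7-[(2E)-but-2-enoyl]-7-hydroxy-5-iodo-6-methyl-3-methylidene-2-oxooctahydro-2H-cyclohepta[b]furan-8-yl (2S)-2-methylbutanoate
Product: 27 (3aS,5R,6S,7S,8S,8aR)-7-[(2E)-but-2-enoyl]-5,7-dihydroxy-6-methyl-3-methylidene-2-oxooctahydro-2H-cyclohepta[b]furan-8-yl (2S)-2-methylbutanoate (CNP0331957.1)
Conditions: AgO2CCF3, acetone–H2O (9:1), 0 °C to rt, dark
Reagents that add atoms: water O
Why: Silver-assisted solvolysis of the secondary iodide, in which the silver ion pulls off iodide while oxygen (water, or the carbonyl oxygen of the C8 ester across the ring, whose dioxacarbenium ion is then hydrolysed) enters from the face opposite to iodine, so that C5 is inverted a second time and its hydroxyl ends cis to the C8 ester as in the original bridge.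

**Compound list**

1 | 1,1-dimethoxypropan-2-one (pyruvaldehyde dimethyl acetal) | CC(=O)C(OC)OC | starting material
2 | (S)-1-phenylethanol | C[C@H](O)c1ccccc1 | starting material
3 | 1-methoxy-1-[(1S)-1-phenylethoxy]propan-2-one (both acetal epimers) | CC(=O)C(OC)O[C@@H](C)c1ccccc1 | intermediate
4 | triethyl({3-methoxy-3-[(1S)-1-phenylethoxy]prop-1-en-2-yl}oxy)silane | C=C(O[Si](CC)(CC)CC)C(OC)O[C@@H](C)c1ccccc1 | intermediate
5 | 3-methylfuran | Cc1ccoc1 | starting material
6 | 1-[(1S)-1-phenylethoxy]-2-(triethylsilyloxy)allyl cation as its triflate (oxocarbenium form) | C=C(O[Si](CC)(CC)CC)C=[O+][C@@H](C)c1ccccc1.[O-]S(=O)(=O)C(F)(F)F | intermediate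
7 | (1R,2S,5R)-6-methyl-2-[(1S)-1-phenylethoxy]-8-oxabicyclo[3.2.1]oct-6-en-3-one (alkoxy group equatorial, trans to the bridge oxygen) | O=C1C[C@H]2O[C@H](C=C2C)[C@@H]1O[C@@H](C)c1ccccc1 | intermediate
8 | (1R,2S,5R)-2-hydroxy-6-methyl-8-oxabicyclo[3.2.1]oct-6-en-3-one | O=C1C[C@H]2O[C@H](C=C2C)[C@@H]1O | intermediate
9 | (1R,2S,5R)-6-methyl-3-oxo-8-oxabicyclo[3.2.1]oct-6-en-2-yl 2-(triphenyl-λ5-phosphanylidene)acetate | O=C1C[C@H]2O[C@H](C=C2C)[C@@H]1OC(=O)C=P(c1ccccc1)(c1ccccc1)c1ccccc1 | intermediate
10 | (5R,8R,8aR)-6-methyl-4,5,8,8a-tetrahydro-2H-5,8-epoxycyclohepta[b]furan-2-one (butenolide, C3=C3a) | O=C1C=C2C[C@H]3O[C@H](C=C3C)[C@@H]2O1 | intermediate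
11 | lithium enolate of the cis-fused lactone (hydride on C3a, syn to the bridge) | [Li+].[O-]C1=C[C@@H]2C[C@H]3O[C@H](C=C3C)[C@@H]2O1 | intermediate
12 | (3aS,5R,8R,8aR)-3-[(dimethylamino)methyl]-6-methyl-3,3a,4,5,8,8a-hexahydro-2H-5,8-epoxycyclohepta[b]furan-2-one (C3 epimers; H3a and H8a cis, syn to the bridge) | O=C1C(CN(C)C)[C@@H]2C[C@H]3O[C@H](C=C3C)[C@@H]2O1 | intermediate
13 | B-alkyl-9-borabicyclo[3.3.1]nonane adduct of 12 (boron on C7, exo; 6-methyl endo) | O=C1C(CN(C)C)[C@@H]2C[C@H]3O[C@H]([C@H](B4C5CCCC4CCC5)[C@H]3C)[C@@H]2O1 | intermediate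
14 | (3aS,5R,6R,7R,8R,8aR)-3-[(dimethylamino)methyl]-7-hydroxy-6-methyloctahydro-2H-5,8-epoxycyclohepta[b]furan-2-one (7-OH exo, 6-CH3 endo) | O=C1C(CN(C)C)[C@@H]2C[C@H]3O[C@H]([C@H](O)[C@H]3C)[C@@H]2O1 | intermediate
15 | (3aS,5R,6S,8S,8aR)-3-[(dimethylamino)methyl]-6-methylhexahydro-2H-5,8-epoxycyclohepta[b]furan-2,7(3H)-dione | O=C1C(CN(C)C)[C@@H]2C[C@H]3O[C@H](C(=O)[C@H]3C)[C@@H]2O1 | intermediate
16 | but-2-yn-1-ol | CC#CCO | starting material
17 | 1-methoxybut-2-yne | CC#CCOC | intermediate
18 | 1-methoxybuta-1,2-diene (racemic) | COC=C=CC | intermediate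
19 | 1-lithio-1-methoxybuta-1,2-diene | [Li]C(OC)=C=CC | intermediate
20 | lithium alkoxide of the C7 adduct, 7-(1-methoxybuta-1,2-dien-1-yl) exo and O endo | O=C1C(CN(C)C)[C@@H]2C[C@H]3O[C@H]([C@]([O-])(C(OC)=C=CC)[C@H]3C)[C@@H]2O1.[Li+] | intermediate
21 | (3aS,5R,6S,7S,8S,8aR)-7-[(2E)-but-2-enoyl]-3-[(dimethylamino)methyl]-7-hydroxy-6-methyloctahydro-2H-5,8-epoxycyclohepta[b]furan-2-one | O=C1C(CN(C)C)[C@@H]2C[C@H]3O[C@H]([C@](O)(C(=O)/C=C/C)[C@H]3C)[C@@H]2O1 | intermediate
22 | trimethylammonium iodide of 21 | O=C1C(C[N+](C)(C)C)[C@@H]2C[C@H]3O[C@H]([C@](O)(C(=O)/C=C/C)[C@H]3C)[C@@H]2O1.[I-] | intermediate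
23 | (3aS,5R,6S,7S,8S,8aR)-7-[(2E)-but-2-enoyl]-7-hydroxy-6-methyl-3-methylideneoctahydro-2H-5,8-epoxycyclohepta[b]furan-2-one | O=C1C(=C)[C@@H]2C[C@H]3O[C@H]([C@](O)(C(=O)/C=C/C)[C@H]3C)[C@@H]2O1 | intermediate
24 | (2S)-2-methylbutanoyl chloride | CC[C@H](C)C(=O)Cl | starting material
25 | (2S)-2-methylbutanoyl iodide | CC[C@H](C)C(=O)I | intermediate
26 | (3aS,5S,6R,7S,8S,8aR)-7-[(2E)-but-2-enoyl]-7-hydroxy-5-iodo-6-methyl-3-methylidene-2-oxooctahydro-2H-cyclohepta[b]furan-8-yl (2S)-2-methylbutanoate (iodine trans to the C8 ester) | C=C1C(=O)O[C@@H]2[C@H]1C[C@H](I)[C@H](C)[C@@](O)(C(=O)/C=C/C)[C@H]2OC(=O)[C@@H](C)CC | intermediate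
27 | (3aS,5R,6S,7S,8S,8aR)-7-[(2E)-but-2-enoyl]-5,7-dihydroxy-6-methyl-3-methylidene-2-oxooctahydro-2H-cyclohepta[b]furan-8-yl (2S)-2-methylbutanoate | C=C1C(=O)O[C@@H]2[C@H]1C[C@@H](O)[C@H](C)[C@@](O)(C(=O)/C=C/C)[C@H]2OC(=O)[C@@H](C)CC | target

**Step count and risks**

Total step count: 14. Longest linear sequence: 12 steps (steps 1 to 8 and 11 to 14); steps 9 and 10 make the allene in a side branch.

Step 3 is the first of the three steps most likely to fail. The two partners may pair in the wrong orientation (the alkoxy-bearing terminus bonding to the methyl-side furan carbon), or the auxiliary may shield the cation face incompletely. The fallback sets out from 5 and uses the Lewis-acid-promoted (4+3) cycloaddition of a 2-(silyloxy)acrolein. 3-Methylfuran and 2-(triisopropylsilyloxy)acrolein F1 are combined with Sc(OTf)3 (cat.) in CH2Cl2 at −78 °C. The first bond then forms by conjugate addition of the most nucleophilic furan carbon (next to the methyl group) to the enal CH2 carbon, so the orientation is fixed by a step of known regiochemistry. Aldol-type closure and silyl shift should give racemic 6-methyl-2-(triisopropylsilyloxy)-8-oxabicyclo[3.2.1]oct-6-en-3-one F2. The racemate is resolved on a chiral stationary phase and the (1R,2S,5R) enantiomer is desilylated with HF·pyridine in THF, which comes back to the route at 8.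

Step 13 is the second. The acyl iodide may acylate the tertiary hydroxyl instead of the bridge oxygen; that hydroxyl may capture the acyloxonium ion at C8 (epoxide formation with the ester left on the C5 oxygen); or iodide may fail to reach the crowded backside of C5. The fallback sets out from 23 and separates ether cleavage from ester formation. Dimethylboron bromide (Me2BBr, CH2Cl2, −78 °C) coordinates the bridge oxygen and delivers bromide to C5, which should give the bromohydrin F3 with the C8 hydroxyl free. This hydroxyl, a secondary one beside the unreactive tertiary one, is then esterified with 24 (pyridine, DMAP, CH2Cl2, 0 °C) to the bromo ester F4. F4 takes the place of 26 in the silver-assisted solvolysis of step 14 and the route is rejoined at 27.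

Step 14 is the third. Elimination toward C6 or C4, a hydride shift in a free secondary cation, or acyl transfer from the C8 oxygen to the new C5 oxygen through the bridged dioxacarbenium ion may compete with substitution. The fallback sets out from 26 and replaces substitution by oxidation and directed reduction. A silver-assisted Kornblum oxidation (AgBF4, DMSO, rt; then Et3N) should give the C5 ketone F5, whatever the stereochemical course at C5. A hydroxyl-directed triacetoxyborohydride reduction (Me4N[BH(OAc)3], MeCN–AcOH, −30 °C) then delivers hydride from the face of the tertiary C7 hydroxyl and should give the 1,3-anti diol, which is 27.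

Further compounds
F1 | step 3 | 2-(triisopropylsilyloxy)prop-2-enal | C=C(O[Si](C(C)C)(C(C)C)C(C)C)C=O
F2 | step 3 | 6-methyl-2-(triisopropylsilyloxy)-8-oxabicyclo[3.2.1]oct-6-en-3-one, racemate (the (1R,2S,5R) enantiomer drawn is the one kept after resolution) | O=C1C[C@H]2O[C@H](C=C2C)[C@@H]1O[Si](C(C)C)(C(C)C)C(C)C
F3 | step 13 | (3aS,5S,6R,7S,8S,8aR)-5-bromo-7-[(2E)-but-2-enoyl]-7,8-dihydroxy-6-methyl-3-methylideneoctahydro-2H-cyclohepta[b]furan-2-one | C=C1C(=O)O[C@@H]2[C@H]1C[C@H](Br)[C@H](C)[C@@](O)(C(=O)/C=C/C)[C@H]2O
F4 | step 13 | (3aS,5S,6R,7S,8S,8aR)-5-bromo-7-[(2E)-but-2-enoyl]-7-hydroxy-6-methyl-3-methylidene-2-oxooctahydro-2H-cyclohepta[b]furan-8-yl (2S)-2-methylbutanoate | C=C1C(=O)O[C@@H]2[C@H]1C[C@H](Br)[C@H](C)[C@@](O)(C(=O)/C=C/C)[C@H]2OC(=O)[C@@H](C)CC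
F5 | step 14 | (3aS,6R,7S,8S,8aR)-7-[(2E)-but-2-enoyl]-7-hydroxy-6-methyl-3-methylidene-2,5-dioxooctahydro-2H-cyclohepta[b]furan-8-yl (2S)-2-methylbutanoate | C=C1C(=O)O[C@@H]2[C@H]1CC(=O)[C@H](C)[C@@](O)(C(=O)/C=C/C)[C@H]2OC(=O)[C@@H](C)CC
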